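## Retrosynthetic overview

1. Eudesmagnolol ⇒ a fluoride-labile bis-silyl precursor; its ring-B allyl group comes from an aryl aldehyde (vinyl Grignard/carbonate, then Pd–formate hydrogenolysis).
2. Aryl–O–C4 bond ⇒ SNAr of the C4 potassium alkoxide of 11-O-TES-cryptomeridiol on a para-formyl-activated 2-aryl-fluorobenzene (the convergent union; C4 is already fixed).
3. Fluoro-biaryl aldehyde ⇒ C–I-selective Suzuki coupling and Stille allylation, from 4-bromophenol and 3-bromo-4-fluorobenzaldehyde (both benzene rings are bought).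
4. Cryptomeridiol ⇒ α-selinene (double Markovnikov HAT hydration) ⇒ (+)-α-cyperone (reductive enol-triflate formation, then C–O hydrogenolysis).
5. Ring order: cyclohexane ring B comes from (+)-dihydrocarvone; ring A is closed onto it by intramolecular aldol condensation of a 1,5-diketone made by auxiliary-controlled Michael addition to ethyl vinyl ketone.

Assumption: commercial (+)-dihydrocarvone is the usual mixture of C2 epimers (both 5R; C2 is re-set in step 1), and α/β refer to the usual eudesmane numbering and drawing (10-CH3 = β).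

## Route

Step 1
Reactants: 1 (+)-dihydrocarvone; 2 (R)-1-phenylethylamine; 3 ethyl vinyl ketone
Product: 6 (2S,5R)-2-methyl-2-(3-oxopentyl)-5-(prop-1-en-2-yl)cyclohexan-1-one, via imine 4 (not isolated), via Michael adduct imine 5 (not isolated)
Conditions: 2 (1.05 equiv), TsOH (cat.), toluene, reflux, Dean–Stark; then 3 (1.5 equiv), 40 °C, 4 d; then 10% aq AcOH, rt
Reagents that add atoms: water (O)
Why: d'Angelo asymmetric Michael addition, in which the more substituted secondary enamine tautomer of chiral imine 4 adds to the enone through a chair-like aza-ene transition state on the face left open by the phenyl group of the (R)-auxiliary, setting the quaternary centre (2S, the future C10 with β-methyl) against the substrate bias before hydrolysis frees the 1,5-diketone.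

Step 2
Reactants: 6 (2S,5R)-2-methyl-2-(3-oxopentyl)-5-(prop-1-en-2-yl)cyclohexan-1-one
Product: 8 (+)-α-cyperone, via ketol 7 (not isolated)
Conditions: NaOMe (0.3 equiv), MeOH, rt → 50 °C
Reagents that add atoms: none
Why: Intramolecular aldol condensation (ring-closing half of a Robinson annulation), in which the ethyl-ketone enolate carbon (C4) attacks the ring carbonyl (C5) to close the six-membered ring A and E1cB dehydration gives the tetrasubstituted enone, with no new stereocentre and C7/C10 untouched.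

Step 3
Reactants: 8 (+)-α-cyperone
Product: 10 5α-eudesma-3,11-dien-3-yl trifluoromethanesulfonate, via lithium enolate 9 (not isolated)
Conditions: Li (2.4 equiv), t-BuOH (1.0 equiv), NH3(l)–THF, −78 °C; isoprene; NH3 evaporated; then PhNTf2 (1.2 equiv), THF, 0 °C → rt; H2O work-up
Reagents that add atoms: N-phenylbis(trifluoromethanesulfonimide) (O=S(=O)(N(c1ccccc1)S(=O)(=O)C(F)(F)F)C(F)(F)F)
Why: Dissolving-metal (Birch-type) enone reduction with regiospecific trapping of the enolate as its triflate, where axial protonation of C5 anti to the angular methyl sets the trans ring fusion (5α-H) and the isolated isopropenyl group is not reduced.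

Step 4
Reactants: 10 5α-eudesma-3,11-dien-3-yl trifluoromethanesulfonate
Product: 11 (−)-α-selinene
Conditions: Pd(OAc)2 (5 mol %), PPh3 (10 mol %), n-Bu3N (3 equiv), HCO2H (2 equiv), DMF, 60 °C
Reagents that add atoms: none
Why: Pd-catalysed formate hydrogenolysis of the enol triflate (Cacchi reduction) replaces C–OTf by C–H without moving the Δ3 double bond or touching C5, C7 and C10.

Step 5
Reactants: 11 (−)-α-selinene
Product: 13 cryptomeridiol, via bis-hydroperoxide 12 (not isolated)
Conditions: Mn(dpm)3 (10 mol %), PhSiH3 (5 equiv), O2 (1 atm), i-PrOH–CH2Cl2, 0 °C → rt; then P(OEt)3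
Reagents that add atoms: dioxygen (O=O)
Why: Mukaiyama (metal-hydride HAT) Markovnikov hydration of both alkenes, in which the tertiary C4 radical is trapped by O2 on the α face, anti to the syn-axial C10 methyl, to give the equatorial 4α-OH (4R), while C11 is not stereogenic.

Step 6
Reactants: 13 cryptomeridiol
Product: 14 11-O-triethylsilylcryptomeridiol
Conditions: TESOTf (1.05 equiv), 2,6-lutidine (2 equiv), CH2Cl2, −78 °C
Reagents that add atoms: triethylsilyl trifluoromethanesulfonate (CC[Si](CC)(CC)OS(=O)(=O)C(F)(F)F)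
Why: Selective silylation (silyl ether protection) of the side-chain carbinol at C11, which is much less hindered than the ring carbinol at C4 flanked by the ring fusion and a geminal axial methyl.

Step 7
Reactants: 15 4-bromophenol
Product: 16 4-bromo-2-iodophenol
Conditions: NIS (1.0 equiv), TsOH·H2O (10 mol %), CH2Cl2, rt
Reagents that add atoms: N-iodosuccinimide (O=C1CCC(=O)N1I)
Why: Electrophilic aromatic iodination goes ortho to the hydroxyl because the para position is blocked by bromine.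

Step 8
Reactants: 16 4-bromo-2-iodophenol
Product: 17 4-bromo-2-iodo-1-{[2-(trimethylsilyl)ethoxy]methoxy}benzene
Conditions: SEMCl (1.2 equiv), i-Pr2NEt (1.5 equiv), CH2Cl2, 0 °C → rt
Reagents that add atoms: 2-(trimethylsilyl)ethoxymethyl chloride (C[Si](C)(C)CCOCCl)
Why: O-alkylation (SEM protection) masks the phenol with a base-, Grignard- and Pd-stable group so that the phenoxide cannot later displace the activated fluoride intramolecularly to a dibenzofuran.

Step 9
Reactants: 18 3-bromo-4-fluorobenzaldehyde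
Product: 19 4-fluoro-3-(4,4,5,5-tetramethyl-1,3,2-dioxaborolan-2-yl)benzaldehyde
Conditions: B2pin2 (1.1 equiv), Pd(dppf)Cl2 (3 mol %), KOAc (3 equiv), dioxane, 90 °C
Reagents that add atoms: bis(pinacolato)diboron (CC1(C)OB(OC1(C)C)B1OC(C)(C)C(C)(C)O1)
Why: Miyaura borylation of the aryl bromide under weakly basic conditions that leave the aldehyde and the C–F bond intact.

Step 10
Reactants: 17 4-bromo-2-iodo-1-{[2-(trimethylsilyl)ethoxy]methoxy}benzene; 19 4-fluoro-3-(4,4,5,5-tetramethyl-1,3,2-dioxaborolan-2-yl)benzaldehyde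
Product: 20 5'-bromo-6-fluoro-2'-{[2-(trimethylsilyl)ethoxy]methoxy}biphenyl-3-carbaldehyde
Conditions: Pd(PPh3)4 (3 mol %), K2CO3 (2 equiv), dioxane–H2O (5:1), 65 °C
Reagents that add atoms: none
Why: Suzuki–Miyaura coupling is chemoselective for C–I over C–Br because oxidative addition to the iodide is much faster, which places the biaryl bond ortho to the protected oxygen.

Step 11
Reactants: 20 5'-bromo-6-fluoro-2'-{[2-(trimethylsilyl)ethoxy]methoxy}biphenyl-3-carbaldehyde
Product: 21 5'-allyl-6-fluoro-2'-{[2-(trimethylsilyl)ethoxy]methoxy}biphenyl-3-carbaldehyde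
Conditions: allylSnBu3 (1.3 equiv), Pd(PPh3)4 (5 mol %), toluene, 100 °C
Reagents that add atoms: allyltributylstannane (C=CC[Sn](CCCC)(CCCC)CCCC)
Why: Stille allylation of the remaining aryl bromide runs under neutral conditions that spare the aldehyde, the aryl fluoride and the SEM ether.

Step 12
Reactants: 14 11-O-triethylsilylcryptomeridiol; 21 5'-allyl-6-fluoro-2'-{[2-(trimethylsilyl)ethoxy]methoxy}biphenyl-3-carbaldehyde
Product: 23 5'-allyl-2'-{[2-(trimethylsilyl)ethoxy]methoxy}-6-{[11-(triethylsilyloxy)-5α-eudesman-4α-yl]oxy}biphenyl-3-carbaldehyde, via potassium alkoxide 22 (not isolated)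
Conditions: KH (1.0 equiv), THF, 0 °C → rt; then 21 (1.2 equiv), THF–DMF (4:1), 0 °C → rt
Reagents that add atoms: none
Why: Nucleophilic aromatic substitution (addition–elimination through a Meisenheimer complex) on the fluoride activated by the para formyl group, in which the tertiary alkoxide reacts at oxygen so the C4–O bond is never broken and the 4R configuration is retained.

Step 13
Reactants: 23 5'-allyl-2'-{[2-(trimethylsilyl)ethoxy]methoxy}-6-{[11-(triethylsilyloxy)-5α-eudesman-4α-yl]oxy}biphenyl-3-carbaldehyde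
Product: 25 methyl 1-aryl-prop-2-en-1-yl carbonate of 23, via magnesium alkoxide 24 (not isolated)
Conditions: CH2=CHMgBr (1.5 equiv), THF, −78 → 0 °C; then ClCO2Me (2 equiv), 0 °C → rt
Reagents that add atoms: vinylmagnesium bromide (C=C[Mg]Br); methyl chloroformate (COC(=O)Cl)
Why: Grignard 1,2-addition to the aldehyde followed by in situ O-acylation of the magnesium alkoxide gives the allylic carbonate, whose new carbinol centre forms as a mixture and is erased in the next step.

Step 14
Reactants: 25 methyl 1-aryl-prop-2-en-1-yl carbonate of 23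
Product: 26 O11-triethylsilyl-O-SEM-eudesmagnolol
Conditions: Pd(OAc)2 (5 mol %), n-Bu3P (20 mol %), HCO2H (2 equiv), Et3N (2.5 equiv), THF, 40 °C
Reagents that add atoms: none
Why: Tsuji Pd-catalysed formate hydrogenolysis of the allylic carbonate, in which hydride is delivered from the Pd–formate to the more substituted (benzylic) terminus of the π-allyl complex to give the terminal allyl arene.

Step 15
Reactants: 26 O11-triethylsilyl-O-SEM-eudesmagnolol
Product: 27 eudesmagnolol
Conditions: TBAF (6 equiv), THF, 60 °C; H2O work-up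
Reagents that add atoms: none
Why: Fluoride-mediated global desilylation, by Si–O cleavage of the tertiary TES ether and fluoride-triggered fragmentation of the SEM group, frees both hydroxyls without touching the tertiary alkyl aryl ether, the allyl groups or any stereocentre.

## Compound list

1 | (+)-dihydrocarvone, (2R,5R)-2-methyl-5-(prop-1-en-2-yl)cyclohexan-1-one (commercial sample also holds the 2S epimer) | CC(=C)[C@@H]1CC[C@@H](C)C(=O)C1 | starting material
2 | (R)-(+)-1-phenylethylamine | C[C@@H](N)c1ccccc1 | starting material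
3 | ethyl vinyl ketone (pent-1-en-3-one) | CCC(=O)C=C | starting material
4 | N-[(1R)-1-phenylethyl]imine of 1 (5R; C2 epimers) | CC(=C)[C@@H]1CCC(C)C(=N[C@H](C)c2ccccc2)C1 | intermediate
5 | N-[(1R)-1-phenylethyl]imine of (2S,5R)-2-methyl-2-(3-oxopentyl)-5-(prop-1-en-2-yl)cyclohexan-1-one | CCC(=O)CC[C@]1(C)CC[C@@H](C(C)=C)CC1=N[C@H](C)c2ccccc2 | intermediate
6 | (2S,5R)-2-methyl-2-(3-oxopentyl)-5-(prop-1-en-2-yl)cyclohexan-1-one | CCC(=O)CC[C@]1(C)CC[C@@H](C(C)=C)CC1=O | intermediate
7 | 5-hydroxyeudesm-11-en-3-one (aldol ketol; 7β-isopropenyl, 10β-methyl; C4 and C5 not defined) | O=C1CC[C@]2(C)CC[C@@H](C(C)=C)CC2(O)C1C | intermediate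
8 | (+)-α-cyperone, (4aS,7R)-1,4a-dimethyl-7-(prop-1-en-2-yl)-4,4a,5,6,7,8-hexahydronaphthalen-2(3H)-one | O=C1CC[C@]2(C)CC[C@@H](C(C)=C)CC2=C1C | intermediate
9 | lithium 5α-eudesma-3,11-dien-3-olate (trans-fused) | CC1=C([O-])CC[C@]2(C)CC[C@@H](C(C)=C)C[C@H]21.[Li+] | intermediate
10 | 5α-eudesma-3,11-dien-3-yl trifluoromethanesulfonate (5α-H, 7β-isopropenyl, 10β-methyl) | CC1=C(OS(=O)(=O)C(F)(F)F)CC[C@]2(C)CC[C@@H](C(C)=C)C[C@H]21 | intermediate
11 | (−)-α-selinene, (2R,4aR,8aR)-4a,8-dimethyl-2-(prop-1-en-2-yl)-1,2,3,4,4a,5,6,8a-octahydronaphthalene | CC1=CCC[C@]2(C)CC[C@@H](C(C)=C)C[C@H]21 | intermediate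
12 | 4α,11-bis(hydroperoxy)-5α-eudesmane | OO[C@]1(C)CCC[C@]2(C)CC[C@@H](C(C)(C)OO)C[C@H]21 | intermediate
13 | cryptomeridiol, (1R,4aR,7R,8aR)-7-(2-hydroxypropan-2-yl)-1,4a-dimethyldecahydronaphthalen-1-ol (5α-eudesmane-4α,11-diol) | O[C@]1(C)CCC[C@]2(C)CC[C@@H](C(C)(C)O)C[C@H]21 | intermediate
14 | 11-O-triethylsilylcryptomeridiol, (1R,4aR,7R,8aR)-1,4a-dimethyl-7-[2-(triethylsilyloxy)propan-2-yl]decahydronaphthalen-1-ol | O[C@]1(C)CCC[C@]2(C)CC[C@@H](C(C)(C)O[Si](CC)(CC)CC)C[C@H]21 | intermediate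
15 | 4-bromophenol | Oc1ccc(Br)cc1 | starting material
16 | 4-bromo-2-iodophenol | Oc1ccc(Br)cc1I | intermediate
17 | 4-bromo-2-iodo-1-{[2-(trimethylsilyl)ethoxy]methoxy}benzene | C[Si](C)(C)CCOCOc1ccc(Br)cc1I | intermediate
18 | 3-bromo-4-fluorobenzaldehyde | O=Cc1ccc(F)c(Br)c1 | starting material
19 | 4-fluoro-3-(4,4,5,5-tetramethyl-1,3,2-dioxaborolan-2-yl)benzaldehyde | O=Cc1ccc(F)c(c1)B1OC(C)(C)C(C)(C)O1 | intermediate
20 | 5'-bromo-6-fluoro-2'-{[2-(trimethylsilyl)ethoxy]methoxy}-[1,1'-biphenyl]-3-carbaldehyde | O=Cc1ccc(F)c(c1)-c1cc(Br)ccc1OCOCC[Si](C)(C)C | intermediate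
21 | 5'-allyl-6-fluoro-2'-{[2-(trimethylsilyl)ethoxy]methoxy}-[1,1'-biphenyl]-3-carbaldehyde | O=Cc1ccc(F)c(c1)-c1cc(CC=C)ccc1OCOCC[Si](C)(C)C | intermediate
22 | potassium C4-alkoxide of 14 | [K+].[O-][C@]1(C)CCC[C@]2(C)CC[C@@H](C(C)(C)O[Si](CC)(CC)CC)C[C@H]21 | intermediate
23 | 5'-allyl-2'-{[2-(trimethylsilyl)ethoxy]methoxy}-6-{[(4R,5R,7R,10R)-11-(triethylsilyloxy)eudesman-4-yl]oxy}-[1,1'-biphenyl]-3-carbaldehyde | O=Cc1ccc(O[C@]2(C)CCC[C@]3(C)CC[C@@H](C(C)(C)O[Si](CC)(CC)CC)C[C@H]32)c(c1)-c1cc(CC=C)ccc1OCOCC[Si](C)(C)C | intermediate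
24 | bromomagnesium 1-aryl-prop-2-en-1-olate from 23 (both carbinol epimers) | C=CC(O[Mg]Br)c1ccc(O[C@]2(C)CCC[C@]3(C)CC[C@@H](C(C)(C)O[Si](CC)(CC)CC)C[C@H]32)c(c1)-c1cc(CC=C)ccc1OCOCC[Si](C)(C)C | intermediate
25 | methyl 1-aryl-prop-2-en-1-yl carbonate (aryl = the biphenyl of 23 in place of CHO; both carbinol epimers) | COC(=O)OC(C=C)c1ccc(O[C@]2(C)CCC[C@]3(C)CC[C@@H](C(C)(C)O[Si](CC)(CC)CC)C[C@H]32)c(c1)-c1cc(CC=C)ccc1OCOCC[Si](C)(C)C | intermediate
26 | O11-triethylsilyl-O-SEM-eudesmagnolol (5,5'-diallylbiphenyl; 2-O-eudesmanyl, 2'-O-SEM, 11-O-TES) | C=CCc1ccc(O[C@]2(C)CCC[C@]3(C)CC[C@@H](C(C)(C)O[Si](CC)(CC)CC)C[C@H]32)c(c1)-c1cc(CC=C)ccc1OCOCC[Si](C)(C)C | intermediate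
27 | eudesmagnolol (magnolol 2-O-[(4R,5R,7R,10R)-11-hydroxyeudesman-4-yl] ether) | C=CCc1ccc(O)c(-c2cc(CC=C)ccc2O[C@]2(C)CCC[C@]3(C)CC[C@@H](C(C)(C)O)C[C@H]32)c1 | target

## Step count and risks

Total steps: 15. Longest linear sequence: 10 (steps 1–6 and 12–15); the biaryl branch (steps 7–11) is made in parallel.

Steps most likely to fail:

Step 12 (SNAr). The alkoxide is tertiary and hindered, the fluoride carries an ortho aryl group, the aldehyde can bind the alkoxide (hemiacetal, Cannizzaro/Tishchenko), and base may isomerise the allyl group. Fallback: form the ether on the unhindered fluoride and build the biaryl afterwards. The potassium alkoxide of 14 (KH, THF) is reacted with 18 (THF–DMF, 0 °C) to give 3-bromo-4-{[11-(triethylsilyloxy)-5α-eudesman-4α-yl]oxy}benzaldehyde F2. In parallel, 17 undergoes I/Mg exchange (i-PrMgCl·LiCl, THF, −20 °C) and trapping with 2-isopropoxy-4,4,5,5-tetramethyl-1,3,2-dioxaborolane to give 2-(5-bromo-2-{[2-(trimethylsilyl)ethoxy]methoxy}phenyl)-4,4,5,5-tetramethyl-1,3,2-dioxaborolane F3. Its bromide is allylated (allylSnBu3, Pd(PPh3)4, toluene, 90 °C) to 2-(5-allyl-2-{[2-(trimethylsilyl)ethoxy]methoxy}phenyl)-4,4,5,5-tetramethyl-1,3,2-dioxaborolane F4. Suzuki coupling of F2 with F4 (Pd(OAc)2/SPhos, K3PO4, toluene–H2O, 80 °C) comes back to 23.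

Step 5 (double HAT hydration). Facial selectivity of O2 trapping at C4 is untested on this substrate, so the 4-epimer may form in quantity, and the trisubstituted alkene may hydrate incompletely. Fallback: from 11, epoxidation of both alkenes with mCPBA (2.2 equiv, NaHCO3, CH2Cl2, 0 °C) goes on the α face of the ring alkene, away from the angular methyl, to give 3α,4α:11,12-diepoxy-5α-eudesmane F1. LiEt3BH (THF, 0 → 65 °C) then delivers hydride to the less substituted carbons C3 and C12 and comes back to 13 with the 4α-oxygen fixed by the epoxide.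

Step 14 (Tsuji hydrogenolysis). Hydride may go partly to the terminal carbon, or Pd–H may isomerise the product, giving the conjugated propenyl arene. Fallback: from 23, NaBH4 (MeOH–THF, 0 °C) gives the benzylic alcohol 5'-allyl-3-(hydroxymethyl)-2'-(SEM-oxy)-6-[(11-triethylsilyloxy-5α-eudesman-4α-yl)oxy]biphenyl F5. MsCl/Et3N then LiCl (CH2Cl2–DMF, 0 °C) gives the corresponding benzylic chloride F6. Stille coupling with tributyl(vinyl)stannane (Pd(PPh3)4, THF, 65 °C) builds the allyl group by sp3–sp2 coupling and comes back to 26, bypassing 25.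

## Further compounds

F1 | step 5 | 3α,4α:11,12-diepoxy-5α-eudesmane (C11 epimers) | O1[C@]2(C)[C@H]1CC[C@]3(C)CC[C@@H](C4(C)CO4)C[C@H]32
F2 | step 12 | 3-bromo-4-{[(4R,5R,7R,10R)-11-(triethylsilyloxy)eudesman-4-yl]oxy}benzaldehyde | O=Cc1ccc(O[C@]2(C)CCC[C@]3(C)CC[C@@H](C(C)(C)O[Si](CC)(CC)CC)C[C@H]32)c(Br)c1
F3 | step 12 | 2-(5-bromo-2-{[2-(trimethylsilyl)ethoxy]methoxy}phenyl)-4,4,5,5-tetramethyl-1,3,2-dioxaborolane | C[Si](C)(C)CCOCOc1ccc(Br)cc1B1OC(C)(C)C(C)(C)O1
F4 | step 12 | 2-(5-allyl-2-{[2-(trimethylsilyl)ethoxy]methoxy}phenyl)-4,4,5,5-tetramethyl-1,3,2-dioxaborolane | C[Si](C)(C)CCOCOc1ccc(CC=C)cc1B1OC(C)(C)C(C)(C)O1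
F5 | step 14 | benzylic alcohol from reduction of 23 (CH2OH in place of CHO) | OCc1ccc(O[C@]2(C)CCC[C@]3(C)CC[C@@H](C(C)(C)O[Si](CC)(CC)CC)C[C@H]32)c(c1)-c1cc(CC=C)ccc1OCOCC[Si](C)(C)C
F6 | step 14 | benzylic chloride from F5 (CH2Cl in place of CHO) | ClCc1ccc(O[C@]2(C)CCC[C@]3(C)CC[C@@H](C(C)(C)O[Si](CC)(CC)CC)C[C@H]32)c(c1)-c1cc(CC=C)ccc1OCOCC[Si](C)(C)C
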